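Atom labels used throughout: the lactone is O1, C2 (carbonyl), C3 (carbinol carbon), C4, C5 (OCH2). C7 is the benzylic CH2 on C4 (3,4-dimethoxyphenyl arm) and C7' is the benzylic CH2 on C3 (syringyl arm). Compounds 1–21 are numbered in the order of the steps below; 21 is the target.

## Analysis of the target

Compound 21 is a dibenzylbutyrolactone lignan of the trachelogenin type: a single γ-lactone ring (O1–C2–C3–C4–C5) carrying a 4-hydroxy-3,5-dimethoxybenzyl group on C3 and a 3,4-dimethoxybenzyl group on C4. It has two adjacent stereocentres: C3, a fully substituted carbinol carbon (S), and C4, a tertiary carbon (S). The two benzyl groups are trans, so the C3 hydroxyl sits cis to the C4 arm. The sensitive groups are the free, electron-rich phenol (oxidation, alkylation), the lactone (opens in base, recloses in acid) and two electron-rich arenes that do not tolerate strong electrophiles or aggressive oxidants. C4 is β to the carbonyl and cannot epimerise, and C3 has no hydrogen, so once set both centres are safe. The hard part is C3: it is quaternary, oxygen-bearing, and its oxygen lies on the face next to the C4 arm, the face an external oxidant would avoid. The strategy rests on the unit C5–C4–C7: an OCH2, a stereogenic CH and a CH2 that ends on an arene, which is the carbon skeleton of (R)-epichlorohydrin 1. If C7 is tied back to C3 as a cyclopropane (bicyclic lactone 6), ring strain lets an aryl nucleophile bond to C7 while C3 becomes an enolate that can take up the second benzyl group.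

## Retrosynthetic reasoning

21 ⇒ 20. The phenol is masked as a benzyl ether and the O–CH2Ph bond is cut last. A benzyl ether survives organomagnesium and organocopper reagents, acid, peracid and hydroxide, and leaves by hydrogenolysis, which touches neither the lactone nor the non-benzylic tertiary alcohol.

20 ⇒ 18 ⇒ 17. The C3–O bond is traced back to a C3–C(acyl) bond. Oxidising a C3 enolate would bring oxygen in anti to the C4 arm, the wrong face. A carbon substituent can instead be placed on the correct face indirectly (it is what remains when the syringylmethyl group enters anti) and then exchanged for oxygen with retention. The forward reaction is a Baeyer–Villiger oxidation of methyl ketone 17, in which the quaternary C3 migrates in preference to methyl, giving acetate 18; hydrolysis gives 20.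

17 ⇒ 15 ⇒ 14. The acetyl group comes from carboxylic acid 15 through acid chloride 16, and 15 from tert-butyl ester 14. The tert-butyl ester is chosen because acid removes it without touching the lactone, and because its bulk protects the ester carbonyl during the organometallic step.

14 ⇒ 6 + 12 + 10 (key disconnection). Two bonds are cut: aryl–C7 and C3–C7'. Cutting here, and not at C3–C4 or C4–C7, leaves C4 as a stereocentre that no step has to create, and turns the C3 problem into an enolate alkylation controlled by the neighbouring C4 substituent. In the forward direction the aryl copper species derived from 12 must open the cyclopropane of 6 at its CH2 only, and the resulting enolate 13 must be C-benzylated by 10 anti to the new C4 arm.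

6 ⇒ 1 + 2. The cyclopropane and lactone are made in one operation from 1 and di-tert-butyl malonate 2. The symmetric di-tert-butyl malonate is used deliberately. With two different ester groups the cyclopropanation would place them at random relative to the hydroxymethyl arm and two different lactones would result. With two identical esters, whichever is cis lactonises and the remaining one is necessarily tert-butyl.

10 ⇒ 9 ⇒ 8 ⇒ 7 and 12 ⇒ 11. The electrophile 10 comes from syringaldehyde 7 by O-benzylation, reduction and bromination. The nucleophile 12 comes from 4-bromo-1,2-dimethoxybenzene 11 and magnesium.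

## Alternatives that were turned down

Alternative 1: The lactone is disconnected at C4–C7 and C3–C7', as in the chosen route, but on a butenolide that already carries the C3 oxygen and a chiral alkoxy group at C5. In the forward step the lithium derivative of 2-(3,4-dimethoxyphenyl)-1,3-dithiane A3 adds to C4 of (5R)-3-(benzyloxy)-5-(l-menthyloxy)furan-2(5H)-one A2 anti to the menthyloxy group. The α-benzyloxy enolate is then benzylated by bromide 10 to give A1.
- For: the C3 oxygen is present from the start, so no carbon-to-oxygen exchange is needed. On this point it is stronger than the chosen strategy. Both stereocentres are relayed from one acetal centre.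
- Against: in A2 the benzyloxy group donates into the C3=C4 bond and lowers the electrophilicity of C4, and the attacking carbanion is tertiary and hindered. The benzylation must build a quaternary carbon next to a carbon bearing a 2-aryl-dithianyl group. A2 needs several steps and a diastereomer separation at the acetal. After A1, desulfurisation, removal of the menthyl acetal, reduction of C5 to CH2 and debenzylation still remain, so the endgame is no shorter.
- Comparison: the chosen strategy reaches its precursor 6 in one step from a cheap chiral-pool epoxide without an auxiliary, and forms both C–C bonds at unhindered primary carbons. It pays for this with the later exchange at C3.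

Alternative 2: The lactone is disconnected at C2–O1/O1–C5 by oxygen insertion, leading back to cyclobutanone A4 ((2S,3S)-2-(benzyloxy)-2-[4-(benzyloxy)-3,5-dimethoxybenzyl]-3-(3,4-dimethoxybenzyl)cyclobutan-1-one). A flavin-dependent Baeyer–Villiger monooxygenase with its nicotinamide cofactor and oxygen would insert oxygen between the carbonyl and the ring CH2 to give the dibenzyl ether A5.
- For: both stereocentres and both arms are already in place, the conditions are mild, and only a double hydrogenolysis would remain. The endgame is shorter than in the chosen route.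
- Against: the required insertion runs against intrinsic migratory aptitude. The quaternary, oxygen-bearing carbon is by far the better migrating group, so only an enzyme pocket could enforce CH2 migration. Enzymes known to do this act on small fused cyclobutanones. A4 is large, poorly water-soluble and fully substituted next to the carbonyl, so acceptance cannot be argued from structure and would need screening. A4 itself, with a quaternary and a tertiary stereocentre on a four-membered ring, has no obvious short enantioselective synthesis.
- Comparison: the chosen strategy takes C4 from 1 and sets C3 by substrate control in a predictable enolate alkylation. It has more steps after the key step, but none depends on finding a catalyst.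

Alternative 3: The lactone is disconnected at C4–C5. Iodomethyl ester A6 (iodomethyl (2S,3E)-2-[4-(benzyloxy)-3,5-dimethoxybenzyl]-4-(3,4-dimethoxyphenyl)-2-hydroxybut-3-enoate) would give an O–CH2 radical under silane chain conditions. This radical closes 5-exo onto the styrene and, after hydrogen transfer to the benzylic radical, gives A7, which is the same compound as 20.
- For: the tertiary alcohol is in place, radical conditions tolerate the free hydroxyl and the arenes, and the product is one hydrogenolysis from 21. This is the shortest endgame of all four plans.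
- Against: the radical carbon can reach the alkene only through the minor ester rotamer, and esters lie almost wholly in the other rotamer, so simple reduction to the methyl ester should compete strongly. The new C4 centre must be set against a quaternary C3 whose hydroxyl and benzyl substituents differ little in size, so poor diastereocontrol is expected. The single stereocentre of A6 needs its own asymmetric construction, and iodomethyl esters are labile alkylating agents.
- Comparison: in the chosen route C4 is never formed in a selective step, and C3 is set by a strong 1,2-induction. It gives up the short endgame for this.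

Key step: step 6

Remark on the chemistry (assumption): in step 1 the potassium enolate of 2 is taken to open the epoxide CH2 of 1 before chloride is displaced. That order leads to the enantiomer of 6 drawn here; the fallback for step 1 covers the other case.

## Route

Step 1
Reactants: 1 (R)-epichlorohydrin; 2 di-tert-butyl malonate
Product: 6 tert-butyl (1R,5R)-2-oxo-3-oxabicyclo[3.1.0]hexane-1-carboxylate, via chlorohydrin alkoxide 3 (not isolated), via epoxy malonate 4 (not isolated), via cyclopropylmethanol alkoxide 5 (not isolated)
Conditions: KOtBu (1.2 equiv), tBuOH–THF, 0 °C → 50 °C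
Reagents that add atoms: none
Why: Tandem epoxide opening, epoxide re-formation, 3-exo-tet cyclopropanation and lactonisation, the established malonate–epichlorohydrin route to 2-oxo-3-oxabicyclo[3.1.0]hexane-1-carboxylates; the malonate carbanion attacks the epoxide CH of 4 with inversion, which sets C5 of 6 as R. Both esters of 5 are tert-butyl, so the alkoxide closes onto whichever is cis, the cis ring fusion fixes C1, and the remaining ester is the tert-butyl ester.

Step 2
Reactants: 7 syringaldehyde (4-hydroxy-3,5-dimethoxybenzaldehyde)
Product: 8 4-(benzyloxy)-3,5-dimethoxybenzaldehyde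
Conditions: BnBr, K2CO3, DMF, 60 °C
Reagents that add atoms: benzyl bromide, BrCc1ccccc1
Why: Williamson etherification of an acidic, para-formyl phenol; the phenoxide is the only nucleophile present.

Step 3
Reactants: 8 4-(benzyloxy)-3,5-dimethoxybenzaldehyde
Product: 9 [4-(benzyloxy)-3,5-dimethoxyphenyl]methanol
Conditions: NaBH4, MeOH–THF, 0 °C
Reagents that add atoms: none
Why: Borohydride reduction of an aromatic aldehyde; nothing else in 8 is reducible under these conditions.

Step 4
Reactants: 9 [4-(benzyloxy)-3,5-dimethoxyphenyl]methanol
Product: 10 4-(benzyloxy)-3,5-dimethoxybenzyl bromide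
Conditions: PBr3 (0.4 equiv), CH2Cl2, 0 °C
Reagents that add atoms: phosphorus tribromide, BrP(Br)Br
Why: Conversion of a benzylic alcohol into the bromide through its phosphite ester, standard for 3,4,5-trialkoxybenzyl alcohols; the short cold reaction leaves the aryl benzyl ether intact, and the bromide is used soon after preparation.

Step 5
Reactants: 11 4-bromo-1,2-dimethoxybenzene
Product: 12 3,4-dimethoxyphenylmagnesium bromide (THF solution, titrated and used directly)
Conditions: Mg turnings, I2 (cat.), THF, 40 °C → rt
Reagents that add atoms: magnesium, [Mg]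
Why: Grignard formation by magnesium insertion into an aryl bromide; the methoxy groups are inert.

Step 6
Reactants: 6 tert-butyl (1R,5R)-2-oxo-3-oxabicyclo[3.1.0]hexane-1-carboxylate; 12 3,4-dimethoxyphenylmagnesium bromide; 10 4-(benzyloxy)-3,5-dimethoxybenzyl bromide
Product: 14 tert-butyl (3S,4R)-3-[4-(benzyloxy)-3,5-dimethoxybenzyl]-4-(3,4-dimethoxybenzyl)-2-oxotetrahydrofuran-3-carboxylate, via bromomagnesium enolate 13 (not isolated)
Conditions: 12 (1.3 equiv), CuI (10 mol%), THF, −40 → −20 °C; then 10 (1.6 equiv), DMPU, −20 °C → rt
Reagents that add atoms: none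
Why: Transmetalation of 12 to copper gives an aryl copper species that attacks the cyclopropane CH2 of 6 in an SN2-like homoconjugate addition; the bond from that CH2 to the doubly activated ring-fusion carbon breaks, strain is released, and the charge is held by the lactone and ester carbonyls as enolate 13 while the aryl–C7 bond forms. The closest known reaction type is the CuI-catalysed opening of 2-oxo-3-oxabicyclo[3.1.0]hexane-1-carboxylates and cyclopropane-1,1-diesters by Grignard reagents, followed by C-alkylation of the malonate-type enolate. No ring is closed: the three-membered ring opens and the lactone is carried through. C4 of 14 is the untouched ring-fusion CH of 6, so its configuration comes directly from 1 (it reads R only because of the priority rules). The new quaternary centre C3 is set in the alkylation: bromide 10 approaches the planar enolate on the face away from the C4 arm, so the two benzyl groups end trans and the ester cis to the C4 arm (3S). The step needs attack at the CH2 and not at the ring-fusion CH (steric access and SN2 character), ring opening in preference to carbonyl addition (copper catalysis, low temperature, bulky tert-butyl ester), and C- over O-benzylation (soft benzylic bromide, DMPU to loosen the magnesium chelate). The excess of 12 is kept small so that its copper-mediated coupling with 10 stays minor.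

Step 7
Reactants: 14 tert-butyl (3S,4R)-3-[4-(benzyloxy)-3,5-dimethoxybenzyl]-4-(3,4-dimethoxybenzyl)-2-oxotetrahydrofuran-3-carboxylate
Product: 15 (3R,4R)-3-[4-(benzyloxy)-3,5-dimethoxybenzyl]-4-(3,4-dimethoxybenzyl)-2-oxotetrahydrofuran-3-carboxylic acid
Conditions: TFA–CH2Cl2 (1:4), 0 °C → rt; evaporation below 30 °C
Reagents that add atoms: none
Why: Acidolysis of a tert-butyl ester by loss of isobutene; the lactone and the aryl benzyl ether tolerate a short exposure at room temperature, and the open ring positions are too hindered for easy tert-butylation. The acid is kept cold and used crude because it is a malonic-type acid that would decarboxylate on heating.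

Step 8
Reactants: 15 (3R,4R)-3-[4-(benzyloxy)-3,5-dimethoxybenzyl]-4-(3,4-dimethoxybenzyl)-2-oxotetrahydrofuran-3-carboxylic acid
Product: 17 (3R,4R)-3-acetyl-3-[4-(benzyloxy)-3,5-dimethoxybenzyl]-4-(3,4-dimethoxybenzyl)dihydrofuran-2(3H)-one, via acid chloride 16 (not isolated)
Conditions: (COCl)2, DMF (cat.), CH2Cl2, 0 °C → rt, evaporate; then Me2CuLi (3 equiv), Et2O–THF, −78 °C
Reagents that add atoms: oxalyl chloride, O=C(Cl)C(=O)Cl (the chlorine of 16); lithium dimethylcuprate, [Li+].C[Cu-]C (the methyl group of 17)
Why: Acid chloride formation followed by cuprate acylation, the standard ketone synthesis from acid chlorides; at −78 °C the cuprate reacts with the acid chloride much faster than with the lactone or the product ketone. C3 has no hydrogen, so neither ketene formation nor epimerisation is possible.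

Step 9
Reactants: 17 (3R,4R)-3-acetyl-3-[4-(benzyloxy)-3,5-dimethoxybenzyl]-4-(3,4-dimethoxybenzyl)dihydrofuran-2(3H)-one
Product: 18 (3S,4S)-3-[4-(benzyloxy)-3,5-dimethoxybenzyl]-4-(3,4-dimethoxybenzyl)-2-oxotetrahydrofuran-3-yl acetate
Conditions: mCPBA (3 equiv), Na2HPO4, CH2Cl2, rt → 40 °C
Reagents that add atoms: 3-chloroperoxybenzoic acid, OOC(=O)c1cccc(Cl)c1
Why: Baeyer–Villiger oxidation of an α,α-disubstituted β-keto ester-type methyl ketone: in the Criegee intermediate the quaternary C3 migrates in preference to methyl, the poorest migrating group, and it migrates with retention. The oxygen therefore takes the place of the acetyl carbon, cis to the C4 arm; the change of both descriptors to S is a priority effect only.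

Step 10
Reactants: 18 (3S,4S)-3-[4-(benzyloxy)-3,5-dimethoxybenzyl]-4-(3,4-dimethoxybenzyl)-2-oxotetrahydrofuran-3-yl acetate
Product: 20 (3S,4S)-3-[4-(benzyloxy)-3,5-dimethoxybenzyl]-4-(3,4-dimethoxybenzyl)-3-hydroxydihydrofuran-2(3H)-one, via lithium dihydroxy carboxylate 19 (not isolated)
Conditions: LiOH·H2O (4 equiv), THF–H2O (3:1), 0 °C → rt; then 1 M HCl to pH 1, rt
Reagents that add atoms: lithium hydroxide, [Li+].[OH-] (lithium and one carboxylate oxygen of 19; one carboxyl oxygen leaves again as water on ring closure)
Why: Saponification of the acetate, with the lactone opening at the same time, then acid-induced relactonisation of the γ-hydroxy acid. Neither stereocentre can epimerise, since C3 is quaternary and C4 is not α to a carbonyl.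

Step 11
Reactants: 20 (3S,4S)-3-[4-(benzyloxy)-3,5-dimethoxybenzyl]-4-(3,4-dimethoxybenzyl)-3-hydroxydihydrofuran-2(3H)-one
Product: 21 (3S,4S)-4-(3,4-dimethoxybenzyl)-3-hydroxy-3-(4-hydroxy-3,5-dimethoxybenzyl)dihydrofuran-2(3H)-one
Conditions: H2 (1 atm), 10% Pd/C, EtOAc–EtOH, rt
Reagents that add atoms: none
Why: Hydrogenolysis of the aryl benzyl ether; the tertiary alcohol is homobenzylic, not benzylic, and the lactone and methyl ethers are inert.

## Compound list

1 | (R)-epichlorohydrin, (2R)-2-(chloromethyl)oxirane | ClC[C@H]1CO1 | starting material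
2 | di-tert-butyl malonate | CC(C)(C)OC(=O)CC(=O)OC(C)(C)C | starting material
3 | potassium alkoxide of di-tert-butyl 2-[(2R)-3-chloro-2-hydroxypropyl]propanedioate | ClC[C@H]([O-])CC(C(=O)OC(C)(C)C)C(=O)OC(C)(C)C.[K+] | intermediate
4 | di-tert-butyl 2-{[(2R)-oxiran-2-yl]methyl}propanedioate | CC(C)(C)OC(=O)C(C[C@@H]1CO1)C(=O)OC(C)(C)C | intermediate
5 | potassium alkoxide of di-tert-butyl (2R)-2-(hydroxymethyl)cyclopropane-1,1-dicarboxylate | [O-]C[C@@H]1CC1(C(=O)OC(C)(C)C)C(=O)OC(C)(C)C.[K+] | intermediate
6 | tert-butyl (1R,5R)-2-oxo-3-oxabicyclo[3.1.0]hexane-1-carboxylate | C1[C@H]2COC(=O)[C@@]12C(=O)OC(C)(C)C | intermediate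
7 | syringaldehyde, 4-hydroxy-3,5-dimethoxybenzaldehyde | COc1cc(C=O)cc(OC)c1O | starting material
8 | 4-(benzyloxy)-3,5-dimethoxybenzaldehyde | COc1cc(C=O)cc(OC)c1OCc1ccccc1 | intermediate
9 | [4-(benzyloxy)-3,5-dimethoxyphenyl]methanol | COc1cc(CO)cc(OC)c1OCc1ccccc1 | intermediate
10 | 4-(benzyloxy)-3,5-dimethoxybenzyl bromide | COc1cc(CBr)cc(OC)c1OCc1ccccc1 | intermediate
11 | 4-bromo-1,2-dimethoxybenzene | COc1ccc(Br)cc1OC | starting material
12 | 3,4-dimethoxyphenylmagnesium bromide | COc1ccc([Mg]Br)cc1OC | intermediate
13 | bromomagnesium enolate of tert-butyl (4R)-4-(3,4-dimethoxybenzyl)-2-oxotetrahydrofuran-3-carboxylate | COc1ccc(C[C@H]2COC(O[Mg]Br)=C2C(=O)OC(C)(C)C)cc1OC | intermediate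
14 | tert-butyl (3S,4R)-3-[4-(benzyloxy)-3,5-dimethoxybenzyl]-4-(3,4-dimethoxybenzyl)-2-oxotetrahydrofuran-3-carboxylate (benzyl groups trans) | COc1ccc(C[C@H]2COC(=O)[C@]2(C(=O)OC(C)(C)C)Cc2cc(OC)c(OCc3ccccc3)c(OC)c2)cc1OC | intermediate
15 | (3R,4R)-3-[4-(benzyloxy)-3,5-dimethoxybenzyl]-4-(3,4-dimethoxybenzyl)-2-oxotetrahydrofuran-3-carboxylic acid | COc1ccc(C[C@H]2COC(=O)[C@]2(C(=O)O)Cc2cc(OC)c(OCc3ccccc3)c(OC)c2)cc1OC | intermediate
16 | (3S,4R)-3-[4-(benzyloxy)-3,5-dimethoxybenzyl]-4-(3,4-dimethoxybenzyl)-2-oxotetrahydrofuran-3-carbonyl chloride | COc1ccc(C[C@H]2COC(=O)[C@]2(C(=O)Cl)Cc2cc(OC)c(OCc3ccccc3)c(OC)c2)cc1OC | intermediate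
17 | (3R,4R)-3-acetyl-3-[4-(benzyloxy)-3,5-dimethoxybenzyl]-4-(3,4-dimethoxybenzyl)dihydrofuran-2(3H)-one | COc1ccc(C[C@H]2COC(=O)[C@]2(C(C)=O)Cc2cc(OC)c(OCc3ccccc3)c(OC)c2)cc1OC | intermediate
18 | (3S,4S)-3-[4-(benzyloxy)-3,5-dimethoxybenzyl]-4-(3,4-dimethoxybenzyl)-2-oxotetrahydrofuran-3-yl acetate | COc1ccc(C[C@H]2COC(=O)[C@]2(OC(C)=O)Cc2cc(OC)c(OCc3ccccc3)c(OC)c2)cc1OC | intermediate
19 | lithium (2S,3S)-2-[4-(benzyloxy)-3,5-dimethoxybenzyl]-3-(3,4-dimethoxybenzyl)-2,4-dihydroxybutanoate | COc1ccc(C[C@@H](CO)[C@@](O)(Cc2cc(OC)c(OCc3ccccc3)c(OC)c2)C(=O)[O-])cc1OC.[Li+] | intermediate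
20 | (3S,4S)-3-[4-(benzyloxy)-3,5-dimethoxybenzyl]-4-(3,4-dimethoxybenzyl)-3-hydroxydihydrofuran-2(3H)-one | COc1ccc(C[C@H]2COC(=O)[C@]2(O)Cc2cc(OC)c(OCc3ccccc3)c(OC)c2)cc1OC | intermediate
21 | (3S,4S)-4-(3,4-dimethoxybenzyl)-3-hydroxy-3-(4-hydroxy-3,5-dimethoxybenzyl)dihydrofuran-2(3H)-one | COc1ccc(C[C@H]2COC(=O)[C@]2(O)Cc2cc(OC)c(O)c(OC)c2)cc1OC | target

## Step count and least certain steps

Total: 11 steps. Longest linear sequence: 9 steps, from syringaldehyde 7 (steps 2, 3, 4, 6, 7, 8, 9, 10, 11). The sequence from 1 is 7 steps, and step 5 is a one-step side branch.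

Step 6 (key step). The most likely failure is sluggish alkylation of the chelated bromomagnesium enolate, so that protonation on work-up, or coupling of leftover aryl Grignard reagent with the bromide, wins over C-benzylation; carbonyl addition of the Grignard reagent before copper transfer is a smaller concern. Fallback, from 6 and 12, returning at 14: the ring opening is run alone and enolate 13 is quenched with aqueous HCl to give tert-butyl (4R)-4-(3,4-dimethoxybenzyl)-2-oxotetrahydrofuran-3-carboxylate F1 (either C3 epimer serves). This isolated β-dicarbonyl compound is then benzylated with 10 and K2CO3 in DMF, where the free potassium enolate is far more nucleophilic and the same anti approach gives 14.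

Step 9. Peracid addition to a ketone flanked by a quaternary, electron-poor carbon may be slow, and then oxidation of the electron-rich arenes by the peracid can overtake the rearrangement. Fallback, from 15 (through 16), returning at 20: the carboxy-inversion sequence. Acid chloride 16 is treated with mCPBA and pyridine in CH2Cl2 at 0 °C to give 3-chlorobenzoyl (3S,4R)-3-[4-(benzyloxy)-3,5-dimethoxybenzyl]-4-(3,4-dimethoxybenzyl)-2-oxotetrahydrofuran-3-carbonyl peroxide F2. Warming F2 in acetonitrile lets C3 migrate from carbon to oxygen with retention, giving (3S,4S)-3-[4-(benzyloxy)-3,5-dimethoxybenzyl]-4-(3,4-dimethoxybenzyl)-2-oxotetrahydrofuran-3-yl 3-chlorobenzoyl carbonate F3. Hydrolysis with LiOH and acidification, as in step 10, then gives 20 without passing through 17 and 18.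

Step 8. The acid chloride sits close to two activated arenes, so intramolecular Friedel–Crafts acylation during its formation or concentration is possible, as is attack of the cuprate on the lactone. Fallback, from 15, returning at 17: the acid is activated without an acid chloride, with isobutyl chloroformate and N-methylmorpholine in THF at −15 °C, as the isobutyl carbonic anhydride of (3S,4R)-3-[4-(benzyloxy)-3,5-dimethoxybenzyl]-4-(3,4-dimethoxybenzyl)-2-oxotetrahydrofuran-3-carboxylic acid F4. Ethereal diazomethane converts F4 into (3R,4R)-3-[4-(benzyloxy)-3,5-dimethoxybenzyl]-3-(diazoacetyl)-4-(3,4-dimethoxybenzyl)dihydrofuran-2(3H)-one F5. Brief treatment of F5 with aqueous HI in CHCl3 reduces the diazoketone to methyl ketone 17.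

Step 1. Direct displacement of chloride by the malonate before epoxide opening leads to the enantiomer of 6, so partial leakage through that path would lower the enantiomeric purity; incomplete lactonisation onto the bulky ester is a second possibility. Fallback, from 2, returning at 6: the order of events is reversed on purpose with a far better leaving group. (R)-Glycidol F6 is converted with Tf2O and pyridine in CH2Cl2 at −30 °C into [(2S)-oxiran-2-yl]methyl trifluoromethanesulfonate F7. The sodium enolate of 2 (NaH, THF) displaces the triflate first and gives 4 directly; 4 then cyclises through 5 to the same enantiomer of 6.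

## Further compounds

F1 | step 6 | tert-butyl (4R)-4-(3,4-dimethoxybenzyl)-2-oxotetrahydrofuran-3-carboxylate (C3 epimers) | COc1ccc(C[C@H]2COC(=O)C2C(=O)OC(C)(C)C)cc1OC
F2 | step 9 | 3-chlorobenzoyl (3S,4R)-3-[4-(benzyloxy)-3,5-dimethoxybenzyl]-4-(3,4-dimethoxybenzyl)-2-oxotetrahydrofuran-3-carbonyl peroxide | COc1ccc(C[C@H]2COC(=O)[C@]2(C(=O)OOC(=O)c2cccc(Cl)c2)Cc2cc(OC)c(OCc3ccccc3)c(OC)c2)cc1OC
F3 | step 9 | (3S,4S)-3-[4-(benzyloxy)-3,5-dimethoxybenzyl]-4-(3,4-dimethoxybenzyl)-2-oxotetrahydrofuran-3-yl 3-chlorobenzoyl carbonate | COc1ccc(C[C@H]2COC(=O)[C@]2(OC(=O)OC(=O)c2cccc(Cl)c2)Cc2cc(OC)c(OCc3ccccc3)c(OC)c2)cc1OC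
F4 | step 8 | isobutyl carbonic anhydride of (3S,4R)-3-[4-(benzyloxy)-3,5-dimethoxybenzyl]-4-(3,4-dimethoxybenzyl)-2-oxotetrahydrofuran-3-carboxylic acid | COc1ccc(C[C@H]2COC(=O)[C@]2(C(=O)OC(=O)OCC(C)C)Cc2cc(OC)c(OCc3ccccc3)c(OC)c2)cc1OC
F5 | step 8 | (3R,4R)-3-[4-(benzyloxy)-3,5-dimethoxybenzyl]-3-(diazoacetyl)-4-(3,4-dimethoxybenzyl)dihydrofuran-2(3H)-one | COc1ccc(C[C@H]2COC(=O)[C@]2(C(=O)C=[N+]=[N-])Cc2cc(OC)c(OCc3ccccc3)c(OC)c2)cc1OC
F6 | step 1 | (R)-glycidol, [(2R)-oxiran-2-yl]methanol | OC[C@@H]1CO1
F7 | step 1 | [(2S)-oxiran-2-yl]methyl trifluoromethanesulfonate | FC(F)(F)S(=O)(=O)OC[C@@H]1CO1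
A1 | alternative 1 | 3-(benzyloxy)-3-[4-(benzyloxy)-3,5-dimethoxybenzyl]-4-[2-(3,4-dimethoxyphenyl)-1,3-dithian-2-yl]-5-(l-menthyloxy)dihydrofuran-2(3H)-one | COc1ccc(C2(SCCCS2)[C@H]2[C@H](O[C@@H]3C[C@H](C)CC[C@H]3C(C)C)OC(=O)[C@]2(OCc2ccccc2)Cc2cc(OC)c(OCc3ccccc3)c(OC)c2)cc1OC
A2 | alternative 1 | (5R)-3-(benzyloxy)-5-(l-menthyloxy)furan-2(5H)-one | O=C1O[C@@H](O[C@@H]2C[C@H](C)CC[C@H]2C(C)C)C=C1OCc1ccccc1
A3 | alternative 1 | 2-(3,4-dimethoxyphenyl)-1,3-dithiane | COc1ccc(C2SCCCS2)cc1OC
A4 | alternative 2 | (2S,3S)-2-(benzyloxy)-2-[4-(benzyloxy)-3,5-dimethoxybenzyl]-3-(3,4-dimethoxybenzyl)cyclobutan-1-one | COc1ccc(C[C@H]2CC(=O)[C@]2(OCc2ccccc2)Cc2cc(OC)c(OCc3ccccc3)c(OC)c2)cc1OC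
A5 | alternative 2 | (3S,4S)-3-(benzyloxy)-3-[4-(benzyloxy)-3,5-dimethoxybenzyl]-4-(3,4-dimethoxybenzyl)dihydrofuran-2(3H)-one | COc1ccc(C[C@H]2COC(=O)[C@]2(OCc2ccccc2)Cc2cc(OC)c(OCc3ccccc3)c(OC)c2)cc1OC
A6 | alternative 3 | iodomethyl (2S,3E)-2-[4-(benzyloxy)-3,5-dimethoxybenzyl]-4-(3,4-dimethoxyphenyl)-2-hydroxybut-3-enoate | COc1ccc(/C=C/[C@@](O)(Cc2cc(OC)c(OCc3ccccc3)c(OC)c2)C(=O)OCI)cc1OC
A7 | alternative 3 | (3S,4S)-3-[4-(benzyloxy)-3,5-dimethoxybenzyl]-4-(3,4-dimethoxybenzyl)-3-hydroxydihydrofuran-2(3H)-one | COc1ccc(C[C@H]2COC(=O)[C@]2(O)Cc2cc(OC)c(OCc3ccccc3)c(OC)c2)cc1OC
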